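## Structural features

The target 20 is a 1-aryltetralin. Ring A is a pentasubstituted benzene (methoxy groups on C6 and C8, hydroxyl on C7) fused through C4a–C8a to the saturated ring B (C1 to C4), and C1 carries a 4-hydroxy-3,5-dimethoxyphenyl group (ring C, attached through C1'). C1 (S), C2 (R) and C3 (R) are three contiguous stereocentres in the all-trans arrangement; C2 and C3 each bear a hydroxymethyl group (C9 and C10), and ring C on C1 is trans to C9. The fragile parts are the two 2,6-dimethoxyphenol units, which are oxidised easily, the doubly benzylic C1 methine next to the C8 methoxy group, which can ionise under acid, and the two primary alcohols, which could capture such a cation. The real difficulty is C1: a crowded carbon that must be joined to two arenes with a defined configuration relative to C2, while C2 and C3 survive intermediates in which C2 is alpha to a carbonyl group. The key step exploits the fact that both arene carbons on C1 are innately nucleophilic positions (C8a is ortho to the C8 and para to the C6 methoxy group; C1' is para to the hydroxyl of ring C), so C1 can be an aldehyde carbon on C2 that is arylated twice. Two further features help: ring A derives from a symmetric 4-oxy-3,5-dimethoxyphenyl unit, so its two ortho carbons are equivalent, and the C9–C2–C3–C10 unit with its trans branches maps onto a trans-disubstituted butyrolactone.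

## Logic of the disconnections

**20 ⇒ 19 ⇒ 18.** No carbon–carbon bond is cut; the benzyl–oxygen bond on the C7 oxygen and the two pivaloyl–oxygen bonds on the C9 and C10 oxygens are put back. The reason is that the cationic ring closure tolerates neither free aliphatic hydroxyl groups (they would trap the C1 cation) nor, in the earlier base and hydride steps, a free ring A phenol. The gain is a substrate, 18, whose only free heteroatom function is the ring C phenol that the key step itself delivers. The demand on the forward steps is mildness toward the C1 methine and the aryl methyl ethers: hydride cleavage of the esters first, neutral hydrogenolysis last.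

**18 ⇒ 15 + 16.** C1–C8a and C1–C1' are cut together. This removes ring B, the stereocentre C1 and the whole of ring C in one move and leaves an acyclic aldehyde, 15, in which C1 is the carbonyl carbon, plus the purchasable phenol 16. The forward step must close the ring faster than 16 attacks the aldehyde intermolecularly, must bring 16 in through its para carbon and trans to the C2 branch, must not let C2 enolise or the C1 cation lose the C2 proton, and must spare the benzyl ether.

**15 ⇒ 14 ⇒ 13 ⇒ 12.** Only bonds to oxygen change: the C1 aldehyde is traced to a primary alcohol, that alcohol to a triisopropylsilyl ether, and the two pivalates to the free C9/C10 diol. The reason is that the alpha-branched, beta-acyloxy aldehyde should be made last and under neutral conditions, and that the C1 oxygen must stay distinguishable from the C9 and C10 oxygens until then. The gain is a set of stable intermediates. The demand is that neither the silyl group nor a pivaloyl group wanders between the C1 and C9 oxygens, because these two arms on C2 differ only in their substituents and an exchange would invert C2. That is why the bulkiest common silyl group and an acidic fluoride source are used.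

**12 ⇒ 11 ⇒ 10.** The C9 and C10 oxygens are rejoined through C9 as a gamma-lactone. In the lactone the three oxygenated carbons are differentiated without any selective reaction: C1 carries the only free hydroxyl, C9 is the acyl carbon and C10 the alkoxy carbon. The five-membered ring is also the device that relays configuration from C3 to C2. The forward demand is that silylation precede reduction, so that hydride never meets a beta-hydroxy carbonyl compound open to retro-aldol cleavage.

**10 ⇒ 8.** C1–C2 is cut; C1 leaves as a one-carbon electrophile at the formaldehyde level. This removes one stereocentre and leaves 8 with a single one. The forward step must add the electrophile trans to the arylmethyl branch; a trans lactone corresponds to the C9/C10 trans relationship in ring B.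

**8 ⇒ 6 ⇒ 5.** The lactone C–O bond is opened, C10 is traced to a methyl ester, and the hydrogens on C3 and C4 are removed to give the C3=C4 alkene. The one stereocentre that has to be created without a neighbour thereby becomes the product of a carboxylate-directed asymmetric hydrogenation. The half-ester already distinguishes C9 (acid) from C10 (ester). The demands are face selection by the catalyst and reduction of the ester in the presence of the carboxylate.

**5 ⇒ 2 + 3, and 2 ⇒ 1.** The C3=C4 double bond is cut into an aromatic aldehyde and a succinate, which are a C7 and a C4 building block of commerce. The forward condensation requires the phenol of 1 to be masked, because a phenoxide para to the formyl group would switch off its electrophilicity; this is the origin of the benzyl ether in 2.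

## Other disconnections considered

**Alternative 1:** The cut goes through C2–C3 and C1–C8a and splits the skeleton into two identical phenylpropanoid halves, held together as the bis-sinapate ester A1 of an anti-pentane-2,4-diyl tether, used as the enantiomer that delivers (1S,2R)-A2. In the forward sense FeCl3 would oxidise both phenols of A1 to phenoxyl radicals, which would couple through their beta carbons (C2–C3). One of the two quinone methides would then tautomerise, restoring its arene and leaving the C3=C4 double bond, and C8a of that arene would add to C1 of the other quinone methide, closing ring B and the nine-membered dilactone of A2.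
- In its favour: the route is biomimetic, both arenes arrive with their final oxygenation and without protecting groups, and two carbon–carbon bonds, ring B and the C1 and C2 stereocentres would come from one operation on a substrate that is one or two steps from commercial material. The 3,5-dimethoxy pattern also blocks the ring positions at which such radicals usually go astray.
- Against it here: in A2 the carbon C3 is sp2, so the third stereocentre must be made afterwards by reducing a hindered conjugated alkene from the correct face or by equilibration next to the ester. The transfer of chirality from the remote tether through a medium ring to C1 and C2 is hard to predict, and free electron-rich phenols under an oxidant invite overoxidation and oligomer formation.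
- Comparison: on step economy and atom economy this alternative is the better plan (roughly half the operations), and it uses the hidden twofold symmetry of the two halves, which the chosen plan ignores. Both plans lean on the same innate nucleophilicity of C8a and are equal there. The chosen plan is the stronger one on stereochemical reliability: C3 comes from a catalyst, C2 from a lactone alkylation and C1 from its neighbour C2, each through a separate and well-understood element, whereas in the dimerisation everything rests on one tether.

**Alternative 2:** The cut is at C1–C1' and C1–C2. Ring C would enter as the aryl bromide A4, and ring A as the N-tosylhydrazone A3 of a ring A benzaldehyde whose C4–C3 tether ends in a malonate. With Pd2(dba)3, a phosphine and LiOtBu, oxidative addition of A4 to zerovalent palladium and decomposition of the diazo compound formed from A3 would give an arylpalladium carbene at C1. Migratory insertion of the aryl group would form C1–C1', and the tethered malonate anion would capture the resulting benzylpalladium species, forming C1–C2 and closing ring B to give A5.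
- In its favour: like the chosen plan it lets C1 take up two bonds in one flask, so on the central idea the two are equal. It is the better plan on regiochemistry at ring C, because the carbon–bromine bond fixes the point of attachment that the chosen plan leaves to the directing effects in 16. The medium is basic, so there is no C1 cation and no acid near the benzyl ethers, and all three benzyl ethers would fall in a single final hydrogenolysis, which is equal to or slightly better than the two-step end game chosen here.
- Against it here: the carbene carbon sits between a methoxy group and the alkyl tether, a crowded place for carbene formation and aryl migration. C1 would be set only relative to C3, a 1,3 relationship across a quaternary C2, which is a weaker control element than the 1,2 relationship used in the chosen plan. C2 arrives as a geminal diester, so one ester carbon has to be excised and C2 set afterwards by protonation or equilibration. A3 needs a regioselective formylation of the crowded ring A and its own asymmetric construction of C3.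
- Comparison: the step count should come out equal or somewhat longer, and atom economy is worse because a carbon is installed and then discarded.

**Alternative 3:** Here ring A itself is cut (C4a–C5, C5–C6, C7–C8 and C8–C8a), leaving the cyclohexenyl diazoketone A6 with all three stereocentres, and methoxyethyne A7. Irradiation of A6 would trigger a Wolff rearrangement (C4a–C5) to a vinylketene, which would add A7 in a [2+2] fashion (C5–C6 and C7–C8). Four-electron opening of the cyclobutenone, six-electron closure (C8–C8a) and tautomerisation would give the phenol A8.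
- In its favour: the stereocentres are assembled on a cyclohexene before the arene exists, so no C1 cation ever stands next to a removable C2 proton; on the integrity of C1 and C2 this plan is the better one. Regiochemistry follows from the polarity of ketene and alkyne rather than from arene directing effects, the conditions are neutral, and four ring bonds are formed in one step against two in the chosen key step.
- Against it here: A8 carries only two of the three ring A oxygens (C6 methoxy, C8 hydroxyl). C8 would have to be methylated and the C7 oxygen introduced afterwards, for example by metalation between the two methoxy groups and oxidation, and two kinds of protecting group then removed. A6, a cyclohexene with three contiguous stereocentres and a diazoacetyl group, needs a long asymmetric synthesis of its own, so the stereochemical problem is moved rather than solved, and A7 is volatile and unstable.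
- Comparison: on structure, ring A of 20 is a symmetric unit that can be bought fully oxygenated, so building it from scratch gains nothing. On step economy this plan is clearly the longer one.

Key step: step 11

Assumption: Ru(OAc)2[(S)-BINAP] is taken to deliver hydrogen to the face of 5 that gives (3R)-6; should the sense be the opposite, Ru(OAc)2[(R)-BINAP] is used and nothing else in the route changes.

In the step names Ar = 4-(benzyloxy)-3,5-dimethoxyphenyl. Atom labels C1 to C4, C4a, C8a, C9, C10 and C1' denote the positions these atoms take in 20.

## Steps

Step 1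
Reactants: 1 syringaldehyde (4-hydroxy-3,5-dimethoxybenzaldehyde)
Product: 2 4-(benzyloxy)-3,5-dimethoxybenzaldehyde
Conditions: BnBr, K2CO3, DMF, 60 °C
Reagents that add atoms: benzyl bromide, BrCc1ccccc1
Why: Williamson etherification of the phenoxide with a reactive benzylic halide; the ether removes the acidic phenol, whose phenoxide would deactivate the para formyl group in the condensation and consume base in the later enolate and hydride steps.

Step 2
Reactants: 2 4-(benzyloxy)-3,5-dimethoxybenzaldehyde; 3 dimethyl succinate
Product: 5 (E)-4-Ar-3-(methoxycarbonyl)but-3-enoic acid, via paraconate lactone 4 (not isolated)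
Conditions: NaOMe, MeOH, reflux; then aq. HCl
Reagents that add atoms: none
Why: Stobbe condensation: the succinate enolate adds to the aldehyde, the alkoxide lactonises onto the distal ester to give 4, and base-induced ring opening (E1cB) delivers the half-ester with the aryl group trans to the ester, leaving the two carboxyl carbons differentiated.

Step 3
Reactants: 5 (E)-4-Ar-3-(methoxycarbonyl)but-3-enoic acid
Product: 6 (3R)-4-Ar-3-(methoxycarbonyl)butanoic acid
Conditions: H2 (10 atm), Ru(OAc)2[(S)-BINAP] (1 mol%), MeOH, 50 °C
Reagents that add atoms: none
Why: Carboxylate-directed asymmetric hydrogenation of an itaconate-type half-ester: the free acid binds to ruthenium and the atropisomeric diphosphine selects the alkene face, which sets C3; a homogeneous ruthenium catalyst of this kind should not hydrogenolyse the aryl benzyl ether.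

Step 4
Reactants: 6 (3R)-4-Ar-3-(methoxycarbonyl)butanoic acid
Product: 8 (4R)-4-(Ar-methyl)dihydrofuran-2(3H)-one, via hydroxy acid 7 (not isolated)
Conditions: LiBH4, THF, 0 °C → rt; then 2 M HCl, rt
Reagents that add atoms: none
Why: Chemoselective borohydride reduction: LiBH4 reduces the methyl ester and leaves the lithium carboxylate, and acidification closes the gamma-lactone; the stereocentre is untouched and ends beta to the carbonyl group, where it can no longer enolise.

Step 5
Reactants: 8 (4R)-4-(Ar-methyl)dihydrofuran-2(3H)-one
Product: 10 (3S,4R)-4-(Ar-methyl)-3-(hydroxymethyl)dihydrofuran-2(3H)-one, via lithium enolate 9 (not isolated)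
Conditions: LiN(iPr)2, THF, −78 °C; CH2O (gas, from cracked paraformaldehyde), −78 → −40 °C; aq. NH4Cl
Reagents that add atoms: formaldehyde, C=O
Why: Aldol addition of a lactone lithium enolate to monomeric formaldehyde; the electrophile approaches the planar enolate from the face opposite to the neighbouring arylmethyl group, so the new stereocentre (the future C2) is set trans to it.

Step 6
Reactants: 10 (3S,4R)-4-(Ar-methyl)-3-(hydroxymethyl)dihydrofuran-2(3H)-one
Product: 11 (3S,4R)-4-(Ar-methyl)-3-{[(triisopropylsilyl)oxy]methyl}dihydrofuran-2(3H)-one
Conditions: iPr3SiCl, imidazole, DMF, rt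
Reagents that add atoms: chlorotriisopropylsilane, CC(C)[Si](Cl)(C(C)C)C(C)C
Why: Imidazole-promoted silylation of a primary alcohol; it blocks retro-aldol cleavage in the hydride step and marks the future C1 oxygen, and the triisopropylsilyl group is chosen because it is the common silyl ether least prone to 1,3 oxygen-to-oxygen migration.

Step 7
Reactants: 11 (3S,4R)-4-(Ar-methyl)-3-{[(triisopropylsilyl)oxy]methyl}dihydrofuran-2(3H)-one
Product: 12 (2R,3R)-2-(Ar-methyl)-3-{[(triisopropylsilyl)oxy]methyl}butane-1,4-diol
Conditions: LiAlH4, THF, 0 °C; aq. potassium sodium tartrate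
Reagents that add atoms: none
Why: Hydride reduction of the lactone to the 1,4-diol; no stereocentre is involved, and the C9 and C10 oxygens appear as the only free hydroxyl groups.

Step 8
Reactants: 12 (2R,3R)-2-(Ar-methyl)-3-{[(triisopropylsilyl)oxy]methyl}butane-1,4-diol
Product: 13 (2R,3R)-2-(Ar-methyl)-3-{[(triisopropylsilyl)oxy]methyl}butane-1,4-diyl bis(2,2-dimethylpropanoate)
Conditions: pivaloyl chloride, pyridine, DMAP (cat.), CH2Cl2, 0 °C → rt
Reagents that add atoms: pivaloyl chloride, CC(C)(C)C(Cl)=O
Why: Nucleophile-catalysed acylation of two primary alcohols; pivalates are acid-stable, weakly nucleophilic spectators for the cationic step and, being hindered, slow to migrate or to be transferred.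

Step 9
Reactants: 13 (2R,3R)-2-(Ar-methyl)-3-{[(triisopropylsilyl)oxy]methyl}butane-1,4-diyl bis(2,2-dimethylpropanoate)
Product: 14 (2R,3S)-2-(Ar-methyl)-3-(hydroxymethyl)butane-1,4-diyl bis(2,2-dimethylpropanoate)
Conditions: HF·pyridine, pyridine, THF, 0 °C → rt
Reagents that add atoms: none
Why: Fluoride-mediated cleavage of the silyl ether under acidic conditions; no free alkoxide is formed, so a 1,3 pivaloyl shift from the C9 oxygen to the C1 oxygen, which would invert C2, has no opportunity.

Step 10
Reactants: 14 (2R,3S)-2-(Ar-methyl)-3-(hydroxymethyl)butane-1,4-diyl bis(2,2-dimethylpropanoate)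
Product: 15 (2R,3R)-4-Ar-2,3-bis[(pivaloyloxy)methyl]butanal
Conditions: Dess–Martin periodinane, NaHCO3, CH2Cl2, 0 °C → rt; crude aldehyde used at once
Reagents that add atoms: none
Why: Dess–Martin oxidation of a primary alcohol under buffered, amine-free conditions, which should leave the alpha stereocentre (C2) and the beta-pivaloyloxy group of the aldehyde intact.

Step 11
Reactants: 15 (2R,3R)-4-Ar-2,3-bis[(pivaloyloxy)methyl]butanal; 16 2,6-dimethoxyphenol
Product: 18 (1S,2R,3R)-7-O-benzyl-lyoniresinol 9,10-dipivalate, via tetralol 17 (not isolated)
Conditions: Bi(OTf)3 (10 mol%), 16 (4 equiv), CH2Cl2, −20 °C → rt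
Reagents that add atoms: none
Why: Bi(OTf)3 (or the TfOH it releases with traces of water) activates the aldehyde of 15, and C8a of ring A, ortho and para to the two methoxy groups, attacks C1 in a Friedel–Crafts hydroxyalkylation that closes ring B in the 6-exo-trig mode with respect to the carbonyl group and gives tetralol 17. The benzylic hydroxyl of 17 then ionises to a C1 cation stabilised by the C8 and C6 methoxy groups, and 16 intercepts it through its carbon para to the hydroxyl, the activated position that is not flanked by a methoxy group, so that C1–C8a and C1–C1' are formed in one flask. The closest known reaction type is the acid-catalysed cyclisation of an aryl-tethered aldehyde to a 1-tetralol followed by Friedel–Crafts arylation of the benzylic cation by an electron-rich arene. The new stereocentre C1 is controlled by C2: the arene should add to the half-chair cation on the face anti to the pivaloyloxymethyl group, a six-membered acyloxonium bridge from the C9 pivalate carbonyl, if it forms, can only be opened with the same 1,2-trans result, and this is also the all-equatorial, thermodynamically preferred arrangement. The step needs ring closure to outrun both intermolecular attack of 16 on the aldehyde and enolisation at C2, which the six-membered transition state and the high nucleophilicity of ring A should secure, and regiochemistry on ring A is not an issue because its two ortho carbons are equivalent. The excess of 16 is there to trap the cation before it loses the C2 proton or alkylates a product molecule, and a catalytic Lewis acid at low temperature is preferred to a stoichiometric strong acid in order to spare the aryl benzyl ether.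

Step 12
Reactants: 18 (1S,2R,3R)-7-O-benzyl-lyoniresinol 9,10-dipivalate
Product: 19 (1S,2R,3R)-7-O-benzyl-lyoniresinol
Conditions: LiAlH4, THF, 0 °C → rt; aq. potassium sodium tartrate
Reagents that add atoms: none
Why: Reductive cleavage of both hindered esters by hydride; the aluminium phenoxide formed from ring C is inert, and the aryl ethers and the three stereocentres are not affected.

Step 13
Reactants: 19 (1S,2R,3R)-7-O-benzyl-lyoniresinol
Product: 20 (1S,2R,3R)-lyoniresinol
Conditions: H2 (1 atm), Pd/C (10 wt%), MeOH/EtOAc, rt
Reagents that add atoms: none
Why: Hydrogenolysis of the aryl benzyl ether on palladium; the conditions are neutral, so the acid-sensitive C1 centre and the oxidation-prone phenols are not endangered, and filtration is the only work-up.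

## Compound list

1 | syringaldehyde (4-hydroxy-3,5-dimethoxybenzaldehyde) | COc1cc(C=O)cc(OC)c1O | starting material
2 | 4-(benzyloxy)-3,5-dimethoxybenzaldehyde | COc1cc(C=O)cc(OC)c1OCc1ccccc1 | intermediate
3 | dimethyl succinate | COC(=O)CCC(=O)OC | starting material
4 | methyl 2-[4-(benzyloxy)-3,5-dimethoxyphenyl]-5-oxotetrahydrofuran-3-carboxylate (paraconate lactone, stereoisomer mixture) | COC(=O)C1CC(=O)OC1c1cc(OC)c(OCc2ccccc2)c(OC)c1 | intermediate (not isolated)
5 | (E)-4-[4-(benzyloxy)-3,5-dimethoxyphenyl]-3-(methoxycarbonyl)but-3-enoic acid | COc1cc(/C=C(\CC(=O)O)C(=O)OC)cc(OC)c1OCc1ccccc1 | intermediate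
6 | (3R)-4-[4-(benzyloxy)-3,5-dimethoxyphenyl]-3-(methoxycarbonyl)butanoic acid | COc1cc(C[C@H](CC(=O)O)C(=O)OC)cc(OC)c1OCc1ccccc1 | intermediate
7 | (3R)-4-[4-(benzyloxy)-3,5-dimethoxyphenyl]-3-(hydroxymethyl)butanoic acid (present as its lithium salt) | COc1cc(C[C@H](CC(=O)O)CO)cc(OC)c1OCc1ccccc1 | intermediate (not isolated)
8 | (4R)-4-{[4-(benzyloxy)-3,5-dimethoxyphenyl]methyl}dihydrofuran-2(3H)-one | COc1cc(C[C@H]2COC(=O)C2)cc(OC)c1OCc1ccccc1 | intermediate
9 | lithium enolate of 8, lithium (3R)-3-{[4-(benzyloxy)-3,5-dimethoxyphenyl]methyl}-2,3-dihydrofuran-5-olate | [Li+].COc1cc(C[C@H]2COC([O-])=C2)cc(OC)c1OCc1ccccc1 | intermediate (not isolated)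
10 | (3S,4R)-4-{[4-(benzyloxy)-3,5-dimethoxyphenyl]methyl}-3-(hydroxymethyl)dihydrofuran-2(3H)-one (3,4-trans) | COc1cc(C[C@H]2COC(=O)[C@@H]2CO)cc(OC)c1OCc1ccccc1 | intermediate
11 | (3S,4R)-4-{[4-(benzyloxy)-3,5-dimethoxyphenyl]methyl}-3-{[(triisopropylsilyl)oxy]methyl}dihydrofuran-2(3H)-one | COc1cc(C[C@H]2COC(=O)[C@@H]2CO[Si](C(C)C)(C(C)C)C(C)C)cc(OC)c1OCc1ccccc1 | intermediate
12 | (2R,3R)-2-{[4-(benzyloxy)-3,5-dimethoxyphenyl]methyl}-3-{[(triisopropylsilyl)oxy]methyl}butane-1,4-diol | COc1cc(C[C@@H](CO)[C@@H](CO[Si](C(C)C)(C(C)C)C(C)C)CO)cc(OC)c1OCc1ccccc1 | intermediate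
13 | (2R,3R)-2-{[4-(benzyloxy)-3,5-dimethoxyphenyl]methyl}-3-{[(triisopropylsilyl)oxy]methyl}butane-1,4-diyl bis(2,2-dimethylpropanoate) | COc1cc(C[C@@H](COC(=O)C(C)(C)C)[C@@H](CO[Si](C(C)C)(C(C)C)C(C)C)COC(=O)C(C)(C)C)cc(OC)c1OCc1ccccc1 | intermediate
14 | (2R,3S)-2-{[4-(benzyloxy)-3,5-dimethoxyphenyl]methyl}-3-(hydroxymethyl)butane-1,4-diyl bis(2,2-dimethylpropanoate) | COc1cc(C[C@@H](COC(=O)C(C)(C)C)[C@@H](CO)COC(=O)C(C)(C)C)cc(OC)c1OCc1ccccc1 | intermediate
15 | (2R,3R)-4-[4-(benzyloxy)-3,5-dimethoxyphenyl]-2,3-bis{[(2,2-dimethylpropanoyl)oxy]methyl}butanal | COc1cc(C[C@@H](COC(=O)C(C)(C)C)[C@@H](C=O)COC(=O)C(C)(C)C)cc(OC)c1OCc1ccccc1 | intermediate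
16 | 2,6-dimethoxyphenol | COc1cccc(OC)c1O | starting material
17 | [(2R,3R)-7-(benzyloxy)-1-hydroxy-6,8-dimethoxy-1,2,3,4-tetrahydronaphthalene-2,3-diyl]bis(methylene) bis(2,2-dimethylpropanoate) (both C1 epimers) | OC1c2c(cc(OC)c(OCc3ccccc3)c2OC)C[C@@H](COC(=O)C(C)(C)C)[C@@H]1COC(=O)C(C)(C)C | intermediate (not isolated)
18 | [(1S,2R,3R)-7-(benzyloxy)-1-(4-hydroxy-3,5-dimethoxyphenyl)-6,8-dimethoxy-1,2,3,4-tetrahydronaphthalene-2,3-diyl]bis(methylene) bis(2,2-dimethylpropanoate) (7-O-benzyl-lyoniresinol 9,10-dipivalate) | COc1cc([C@H]2c3c(cc(OC)c(OCc4ccccc4)c3OC)C[C@@H](COC(=O)C(C)(C)C)[C@@H]2COC(=O)C(C)(C)C)cc(OC)c1O | intermediate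
19 | 4-[(1S,2R,3R)-7-(benzyloxy)-2,3-bis(hydroxymethyl)-6,8-dimethoxy-1,2,3,4-tetrahydronaphthalen-1-yl]-2,6-dimethoxyphenol (7-O-benzyl-lyoniresinol) | COc1cc([C@H]2c3c(cc(OC)c(OCc4ccccc4)c3OC)C[C@@H](CO)[C@@H]2CO)cc(OC)c1O | intermediate
20 | (1S,2R,3R)-lyoniresinol, (6R,7R,8S)-8-(4-hydroxy-3,5-dimethoxyphenyl)-6,7-bis(hydroxymethyl)-1,3-dimethoxy-5,6,7,8-tetrahydronaphthalen-2-ol | COc1cc([C@H]2c3c(cc(OC)c(O)c3OC)C[C@@H](CO)[C@@H]2CO)cc(OC)c1O | target

## Step count and least certain steps

Total number of steps: 13. Longest linear sequence: 13 steps, from 1 to 20; 3 and 16 are purchased and enter at steps 2 and 11.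

**Step 11 (key step).** The most likely failures are attack of 16 on the activated aldehyde before ring closure, loss of the C2 proton from the C1 cation followed by reprotonation (which would erode the C2 configuration), entry of 16 through a carbon next to a methoxy group, and benzyl transfer from the ring A ether to the excess phenol. The fallback sets out from 15 and comes back at 20; it attaches ring C as a carbanion and closes ring B afterwards. Purchased 4-bromo-2,6-dimethoxyphenol is benzylated (BnBr, K2CO3, DMF) to 5-bromo-2-(benzyloxy)-1,3-dimethoxybenzene F1 (the same compound as A4). Bromine–lithium exchange (n-BuLi, THF, −78 °C) and addition of the aryllithium to 15 should give the diaryl carbinol F2 as a mixture of carbinol epimers. Brief treatment with CF3CO2H in CH2Cl2 at 0 °C ionises the carbinol, and C8a closes ring B on the diarylmethyl cation, trans to the C2 branch, to give the dibenzyl dipivalate F3. LiAlH4 then gives the dibenzyl diol F4, and hydrogenolysis of both benzyl ethers (H2, Pd/C) gives 20.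

**Step 5.** The most likely failures are addition of further formaldehyde units to the aldolate, retro-aldol loss or dehydration to the alpha-methylene lactone on work-up, and incomplete trans selectivity. The fallback sets out from 8 and comes back at 14; it replaces the aldol by an alkylation that brings the C1 oxygen in already protected. The enolate 9 is alkylated with 2-(trimethylsilyl)ethoxymethyl chloride (THF, −78 °C) to give the trans ether lactone F5. LiAlH4 gives the diol F6 and pivaloylation (pivaloyl chloride, pyridine, DMAP) the dipivalate F7. BF3·OEt2 in CH2Cl2 at 0 °C cleaves the 2-(trimethylsilyl)ethyl ether by beta-silyl fragmentation and gives 14, so that the silylation and desilylation steps are not needed.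

**Step 10.** The most likely failure is beta-elimination of pivalic acid from 15, or epimerisation at C2, during oxidation, work-up or storage. The fallback sets out from 8 and comes back at 18; C1 is introduced at the aldehyde oxidation level as a dimethyl acetal, so that no free aldehyde is ever handled. 8 is converted into its trimethylsilyl ketene acetal F8 (LiN(iPr)2, Me3SiCl, THF, −78 °C). Mukaiyama-type addition of F8 to trimethyl orthoformate under Me3SiOTf catalysis, anti to the arylmethyl group, should give the trans dimethoxymethyl lactone F9. LiAlH4 gives the diol acetal F10 and pivaloylation the dipivalate acetal F11. F11 is then treated with 16 and Bi(OTf)3 in CH2Cl2: the acetal ionises to an oxocarbenium ion, C8a attacks it, the second methoxy group leaves from C1 and 16 adds, which gives 18.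

**Step 3.** The most likely failure is insufficient enantioselectivity; an inverted sense of induction is answered by the antipodal ligand. The fallback sets out from 5 and comes back at 6; it replaces asymmetric catalysis by classical resolution. 5 is hydrogenated with Ru(OAc)2(rac-BINAP) in MeOH to the racemic acid F12. Crystallisation with the 1-phenylethylamine enantiomer that forms the less soluble salt of the (R)-acid gives the diastereomerically pure ammonium salt F13, and aq. HCl releases enantiopure 6.

## Further compounds

F1 | step 11 | 5-bromo-2-(benzyloxy)-1,3-dimethoxybenzene | COc1cc(Br)cc(OC)c1OCc1ccccc1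
F2 | step 11 | (2R,3R)-2-{[4-(benzyloxy)-3,5-dimethoxyphenyl]methyl}-3-{[4-(benzyloxy)-3,5-dimethoxyphenyl](hydroxy)methyl}butane-1,4-diyl bis(2,2-dimethylpropanoate) (carbinol epimers) | COc1cc(C[C@@H](COC(=O)C(C)(C)C)[C@@H](C(O)c2cc(OC)c(OCc3ccccc3)c(OC)c2)COC(=O)C(C)(C)C)cc(OC)c1OCc1ccccc1
F3 | step 11 | [(1S,2R,3R)-7-(benzyloxy)-1-[4-(benzyloxy)-3,5-dimethoxyphenyl]-6,8-dimethoxy-1,2,3,4-tetrahydronaphthalene-2,3-diyl]bis(methylene) bis(2,2-dimethylpropanoate) | COc1cc([C@H]2c3c(cc(OC)c(OCc4ccccc4)c3OC)C[C@@H](COC(=O)C(C)(C)C)[C@@H]2COC(=O)C(C)(C)C)cc(OC)c1OCc1ccccc1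
F4 | step 11 | [(1S,2R,3R)-7-(benzyloxy)-1-[4-(benzyloxy)-3,5-dimethoxyphenyl]-6,8-dimethoxy-1,2,3,4-tetrahydronaphthalene-2,3-diyl]dimethanol | COc1cc([C@H]2c3c(cc(OC)c(OCc4ccccc4)c3OC)C[C@@H](CO)[C@@H]2CO)cc(OC)c1OCc1ccccc1
F5 | step 5 | (3S,4R)-4-{[4-(benzyloxy)-3,5-dimethoxyphenyl]methyl}-3-{[2-(trimethylsilyl)ethoxy]methyl}dihydrofuran-2(3H)-one | COc1cc(C[C@H]2COC(=O)[C@@H]2COCC[Si](C)(C)C)cc(OC)c1OCc1ccccc1
F6 | step 5 | (2R,3R)-2-{[4-(benzyloxy)-3,5-dimethoxyphenyl]methyl}-3-{[2-(trimethylsilyl)ethoxy]methyl}butane-1,4-diol | COc1cc(C[C@@H](CO)[C@@H](COCC[Si](C)(C)C)CO)cc(OC)c1OCc1ccccc1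
F7 | step 5 | (2R,3S)-2-{[4-(benzyloxy)-3,5-dimethoxyphenyl]methyl}-3-{[2-(trimethylsilyl)ethoxy]methyl}butane-1,4-diyl bis(2,2-dimethylpropanoate) | COc1cc(C[C@@H](COC(=O)C(C)(C)C)[C@@H](COCC[Si](C)(C)C)COC(=O)C(C)(C)C)cc(OC)c1OCc1ccccc1
F8 | step 10 | (3R)-3-{[4-(benzyloxy)-3,5-dimethoxyphenyl]methyl}-5-[(trimethylsilyl)oxy]-2,3-dihydrofuran | COc1cc(C[C@H]2COC(O[Si](C)(C)C)=C2)cc(OC)c1OCc1ccccc1
F9 | step 10 | (3S,4R)-4-{[4-(benzyloxy)-3,5-dimethoxyphenyl]methyl}-3-(dimethoxymethyl)dihydrofuran-2(3H)-one | COc1cc(C[C@H]2COC(=O)[C@@H]2C(OC)OC)cc(OC)c1OCc1ccccc1
F10 | step 10 | (2R,3R)-2-{[4-(benzyloxy)-3,5-dimethoxyphenyl]methyl}-3-(dimethoxymethyl)butane-1,4-diol | COc1cc(C[C@@H](CO)[C@@H](C(OC)OC)CO)cc(OC)c1OCc1ccccc1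
F11 | step 10 | (2R,3R)-2-{[4-(benzyloxy)-3,5-dimethoxyphenyl]methyl}-3-(dimethoxymethyl)butane-1,4-diyl bis(2,2-dimethylpropanoate) | COc1cc(C[C@@H](COC(=O)C(C)(C)C)[C@@H](C(OC)OC)COC(=O)C(C)(C)C)cc(OC)c1OCc1ccccc1
F12 | step 3 | racemic 4-[4-(benzyloxy)-3,5-dimethoxyphenyl]-3-(methoxycarbonyl)butanoic acid | COc1cc(CC(CC(=O)O)C(=O)OC)cc(OC)c1OCc1ccccc1
F13 | step 3 | 1-phenylethylammonium (3R)-4-[4-(benzyloxy)-3,5-dimethoxyphenyl]-3-(methoxycarbonyl)butanoate (one diastereomer; configuration of the amine not encoded in the SMILES) | COc1cc(C[C@H](CC(=O)[O-])C(=O)OC)cc(OC)c1OCc1ccccc1.CC([NH3+])c1ccccc1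
A1 | alternative 1 | anti-pentane-2,4-diyl bis[(E)-3-(4-hydroxy-3,5-dimethoxyphenyl)prop-2-enoate] (one enantiomer; configuration of the tether not encoded in the SMILES of A1 and A2) | COc1cc(/C=C/C(=O)OC(C)CC(C)OC(=O)/C=C/c2cc(OC)c(O)c(OC)c2)cc(OC)c1O
A2 | alternative 1 | pentanediol-bridged (1S,2R)-7-hydroxy-1-(4-hydroxy-3,5-dimethoxyphenyl)-6,8-dimethoxy-1,2-dihydronaphthalene-2,3-dicarboxylate (nine-membered dilactone) | COc1cc([C@H]2c3c(cc(OC)c(O)c3OC)C=C5C(=O)OC(C)CC(C)OC(=O)[C@H]25)cc(OC)c1O
A3 | alternative 2 | N-tosylhydrazone of dimethyl 2-[(2R)-1-(benzyloxy)-3-[4-(benzyloxy)-2-formyl-3,5-dimethoxyphenyl]propan-2-yl]malonate | COc1cc(C[C@@H](COCc2ccccc2)C(C(=O)OC)C(=O)OC)c(C=NNS(=O)(=O)c2ccc(C)cc2)c(OC)c1OCc1ccccc1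
A4 | alternative 2 | 5-bromo-2-(benzyloxy)-1,3-dimethoxybenzene | COc1cc(Br)cc(OC)c1OCc1ccccc1
A5 | alternative 2 | dimethyl (1S,3R)-7-(benzyloxy)-3-[(benzyloxy)methyl]-1-[4-(benzyloxy)-3,5-dimethoxyphenyl]-6,8-dimethoxy-3,4-dihydronaphthalene-2,2(1H)-dicarboxylate | COc1cc([C@H]2c3c(cc(OC)c(OCc4ccccc4)c3OC)C[C@@H](COCc3ccccc3)C2(C(=O)OC)C(=O)OC)cc(OC)c1OCc1ccccc1
A6 | alternative 3 | 2-diazo-1-{3-[3,5-dimethoxy-4-(methoxymethoxy)phenyl]-4,5-bis{[(tert-butyldimethylsilyl)oxy]methyl}cyclohex-1-en-1-yl}ethan-1-one, stereocentres as at C1, C2 and C3 of 20 | COc1cc([C@H]2C=C(C(=O)C=[N+]=[N-])C[C@@H](CO[Si](C)(C)C(C)(C)C)[C@@H]2CO[Si](C)(C)C(C)(C)C)cc(OC)c1OCOC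
A7 | alternative 3 | methoxyethyne | COC#C
A8 | alternative 3 | (1S,2R,3R)-2,3-bis{[(tert-butyldimethylsilyl)oxy]methyl}-1-[3,5-dimethoxy-4-(methoxymethoxy)phenyl]-6-methoxy-1,2,3,4-tetrahydronaphthalen-8-ol | COc1cc([C@H]2c3c(cc(OC)cc3O)C[C@@H](CO[Si](C)(C)C(C)(C)C)[C@@H]2CO[Si](C)(C)C(C)(C)C)cc(OC)c1OCOC
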